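## Structural features

The target is a 2,3-dihydrobenzofuran (O1, C2, C3, C3a–C7a) with a methoxy group at C7, a 3-hydroxypropyl chain at C5 and a hydroxymethyl group at C3. C2 is bonded to C1' of a cyclohexane that carries a tertiary hydroxyl at C1', a secondary hydroxyl at C3' and a methoxy group at C4'. The five stereocentres are (2S,3R,1'S,3'S,4'S): C3, C2 and C1' are contiguous with the C2 and C3 substituents trans, the C1' and C3' hydroxyls are cis (1,3), and the C4' methoxy group is trans to the C3' hydroxyl. Fragile points are the C2–O1 aryl ether, which is β to any carbonyl on the C3 side and can be lost by E1cB ring opening; the tertiary carbinol, which passes a silyl or acyl group to a neighbouring alkoxide; three free hydroxyls; and an electron-rich arene. The real difficulty is C1': its two ring arms, C2' and C6', are both methylene groups and differ only further along the ring, so C1' must be set while the ring is built and C2 must then be set next to a neighbour that gives it no bias. The cyclohexane pattern (cis-1,3-diol, trans-3',4'-dioxygenation) is the signature of a hydroxyl-directed epoxidation of a C3'=C4' alkene followed by diaxial opening at C4'. The plan exploits the fact that C3 is bonded to C3a and carries exactly one oxidised carbon: moving the arene bond from C3 to that exocyclic carbon turns the five-membered ring into a chroman-4-one whose carbonyl carbon is the hydroxymethyl carbon, which is what a Wolff ring contraction does in the forward sense.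

## Logic of the disconnections

27 ⇒ 26 + 2. The C4'–OMe bond is cut. The trans arrangement of the C3' and C4' oxygens is what anti opening of a C3'/C4' oxirane gives. Two stereocentres collapse into the geometry of one three-membered ring. The forward step must attack C4' and not C3'; in the chair with the large C1' substituent equatorial only attack at C4' is diaxial.

26 ⇒ 25. Both C–O bonds of the oxirane are cut. Its oxygen is cis to the C1' hydroxyl and can be delivered by it. What remains is a cyclohex-3-ene whose only stereocentre is C1'. The forward step needs the C1' hydroxyl free and axial and a metal peroxide that binds it.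

25 ⇒ 24 ⇒ 23. No skeletal bond is cut: two O-protecting bonds are restored and the hydroxymethyl carbon is raised to the ester level, because an ester is what capture of a ketene gives. The C1' oxygen must be capped while C3 is an ester under base, since a free alkoxide would lactonise onto a cis ester and hold C3 in the wrong configuration. The cap must survive base and hydride, must not migrate, and should leave together with the side-chain cap.

23 ⇒ 20 + 2 (key disconnection). The C3–C3a bond is cut and C3a is reconnected to the ester carbon, which becomes the C4 carbonyl of a 3-diazochroman-4-one; the ester O–Me bond goes to 2. The trans C2/C3 pair reduces to the single stereocentre C2, because C3 becomes an epimerisable ester α-carbon controlled by C2. A six-membered β-aryloxy aryl ketone is also far easier to assemble than the five-membered ring. The forward step must let nitrogen loss and aryl migration outrun carbene chemistry at the adjacent C2–H, and C2 must survive the base that equilibrates C3.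

20 ⇒ 18. The C3=N2 bond is cut. C3 must be activated without letting its enolate expel the C2–O1 phenoxide, which would scramble C2.

18 ⇒ 17. The O1–C2 bond is cut (oxa-Michael retron). Ring and C2 stereocentre vanish together and an E enone remains. Since the arms of C1' are nearly identical, the substrate cannot choose the enone face; the forward step must be catalyst-controlled and kinetic.

17 ⇒ 6 + 16. The enone C=C bond (the later C2–C3) is cut. This gives two halves of similar size, with the only stereocentre in 16. 16 has no α-hydrogen, so only one condensation direction exists. Under hydroxide a silyl ether on the C1' oxygen would shift to the aldolate oxygen and be eliminated, so an acetal cap is used instead; the quench must also stop the phenoxide from closing the ring without the catalyst.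

6 ⇒ 5 ⇒ 1. The aryl–acyl bond is cut, together with the side-chain O–Si bond. The phenol oxygen of 1 directs the acyl group, and with the para and one ortho position occupied only the required carbon is free. The acid must effect the rearrangement without cleaving the aryl methyl ether.

16 ⇒ 15 ⇒ 14 ⇒ 13 ⇒ 11 + 12. After adjusting the oxidation level and the groups on the C1' oxygen, the C1'–C2' and C5'–C6' bonds are cut in a Diels–Alder sense. This is the only moment at which the two arms of C1' differ while the stereocentre forms, because they arise from the two faces of a prochiral alkene. Facial control is demanded and is met by a five-membered acetal whose tert-butyl group shields one face. 11 ⇒ 9 ⇒ 7 + 8 traces that acetal to the chiral pool; 9 must be the pure cis isomer, because the trans isomer leads to the enantiomer of 11.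

## Other disconnections considered

Alternative 1: The cut removes the C3' hydroxyl and the C4' hydrogen and restores a C3'=C4' enol ether, so that the whole oxygenation pattern of the cyclohexane is traced to the C1' oxygen.
- Forward step: the hydrodimethylsilyl ether A1 would undergo platinum-catalysed intramolecular hydrosilylation to the bridged oxasilolane A2 (C3'–Si and C4'–H on the same face). Tamao–Fleming oxidation would then give the diol ester A3 with retention at C3'.
- In favour: the tether can reach the alkene only from the face of the C1' oxygen, so the cis-1,3-diol is fixed by geometry. Syn addition puts the C4' hydrogen on that face, which leaves the methoxy group trans. No regiochemical question of the epoxide-opening kind arises. On the control of C3' and C4' it is the equal of steps 15 and 16, arguably the better.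
- Against: it solves only the cyclohexane. A3 must still be joined through its ester carbon to the arene, and C2, C3 and the dihydrofuran ring must be built next to a finished, densely oxygenated ring. The enol ether of A1 is acid-labile, the bridge needs the silyloxy group axial, and A1 needs its own enantioselective cycloaddition.
- Comparison: mechanistically both plans relay from C1' by intramolecular delivery. Structurally the alternative sets the ring stereocentres early, the chosen plan in its last two steps. In step economy it needs an extra oxidation and leaves the harder half of the molecule open.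

Alternative 2: The cut is C1'–C2', which opens the cyclohexane to the diketone A4, in which C1' is a ketone on C2 of a finished dihydrobenzofuran.
- Forward step: a chiral secondary amine would form the enamine of the methyl ketone, which attacks the C1' carbonyl (6-enolendo-exo-trig aldol) to give the β-hydroxy ketone A5. A 1,3-syn reduction of the C3' ketone (Narasaka–Prasad) would follow.
- In favour: C1' is created while its two arms are different (one is the nucleophile) and next to C2, so both the α-aryloxy stereocentre and the catalyst can steer the carbinol. On the C1'/C2 relationship it is better than the chosen plan, which relies on a catalyst alone. As a ring-forming C–C bond construction under mild conditions it is the equal of step 12.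
- Against: in A4, C2 is α to the C1' ketone and C4' is α to the methyl ketone, so both are open to epimerisation under amine catalysis. Enamine formation can also occur on the C4' or C6' side, and the aldol is reversible. A4 presupposes the trans dihydrobenzofuran, made by other means, and a further stereoselective reduction is needed.
- Comparison: the chosen plan sets each stereocentre either where it cannot enolise or under thermodynamic control; the alternative carries three labile centres through its key step. In step economy it is longer, because the dihydrofuran ring lies outside the step.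

Alternative 3: The cut is C2–C3 and O1–C2, a [4+1] disconnection of the dihydrofuran into the phenol sulfone A6 and the acyl sulfonium ylide A7.
- Forward step: carbonate base would unmask the ortho-quinone methide from A6. The ylide carbon of A7 would add to the methide carbon, and the phenoxide would close the ring by displacing the sulfide, giving the trans ketone A8. Allyl addition under chelation with O1 and ring-closing metathesis would give the carbinol A9, which corresponds to 25 with two hydroxyls still protected.
- In favour: two bonds, the ring and both C2 and C3 form in one convergent step, trans by the anti closure and by thermodynamics. C1' is then set from C2 by 1,2-chelation control while its arms are still different (allyl against butenyl). This is a better answer to the C1'/C2 problem than step 10, and the sequence is probably shorter.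
- Against: neither A6 nor A7 is chiral, so absolute configuration needs a chiral ylide or catalyst. That is less secure for an alkyl-substituted quinone methide, which can tautomerise to a vinyl phenol. C2 of A8 is α to a ketone, and the benzyl ether can be removed only after the alkene is consumed.
- Comparison: the alternative wins on convergence and relative stereocontrol. The chosen plan wins on absolute control (chiral-pool auxiliary for C1', thermodynamic C3) and forms one bond in a rearrangement with no intermolecular selectivity issue.

Key step: step 12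

Remark: the key-step pair 20/23 carries (2S,1'S) and trans C2/C3, consistent with the (2S,3R,1'S,3'S,4'S) target; the tertiary oxygen is capped as a methoxymethyl ether instead of a silyl ether, with the skeletons unchanged.

Assumption: the quinidine-derived thiourea of step 10 is taken to give (2S)-18; if its sense of induction is the opposite, the quinine-derived pseudo-enantiomer is used and nothing else changes.

## Steps

Step 1
Reactants: 1 dihydroconiferyl alcohol; 2 methanol
Product: 5 1-[2-hydroxy-5-(3-hydroxypropyl)-3-methoxyphenyl]ethan-1-one, via diacetate 3 (not isolated), via acetoxypropyl ketone 4 (not isolated)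
Conditions: Ac2O, BF3·OEt2, 90 °C; then MeOH, 65 °C
Reagents that add atoms: acetic anhydride CC(=O)OC(C)=O
Why: Both hydroxyls are acetylated and the aryl acetate undergoes a BF3-mediated Fries rearrangement; with the para position and one ortho position occupied the acyl group can settle only at the free ortho carbon, where the product is held as a boron chelate. Warm methanol breaks the chelate and, with BF3 as catalyst, transesterifies the primary acetate.

Step 2
Reactants: 5 1-[2-hydroxy-5-(3-hydroxypropyl)-3-methoxyphenyl]ethan-1-one
Product: 6 1-[5-(3-{[tert-butyl(dimethyl)silyl]oxy}propyl)-2-hydroxy-3-methoxyphenyl]ethan-1-one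
Conditions: TBSCl, imidazole, CH2Cl2, 0 °C
Reagents that add atoms: tert-butyl(chloro)dimethylsilane CC(C)(C)[Si](C)(C)Cl
Why: Silylation of the primary alcohol; the phenol is hydrogen-bonded to the ortho carbonyl and far less nucleophilic.

Step 3
Reactants: 7 (R)-lactic acid; 8 pivalaldehyde
Product: 9 (2R,5R)-2-tert-butyl-5-methyl-1,3-dioxolan-4-one
Conditions: TsOH·H2O (cat.), pentane, reflux, −H2O; crystallisation from pentane, −78 °C
Reagents that add atoms: none
Why: Acid-catalysed acetalisation of the α-hydroxy acid with azeotropic removal of water; the cis isomer is favoured and is purified by cold crystallisation, which matters because the trans isomer would lead to the enantiomer of 11.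

Step 4
Reactants: 9 (2R,5R)-2-tert-butyl-5-methyl-1,3-dioxolan-4-one
Product: 11 (2R)-2-tert-butyl-5-methylidene-1,3-dioxolan-4-one, via bromide 10 (not isolated)
Conditions: NBS, AIBN (cat.), cyclohexane, reflux; then Et3N, 0 °C to rt
Reagents that add atoms: none
Why: Wohl–Ziegler radical bromination at C5 (captodative radical between O and C=O) followed by E2 loss of HBr; the acetal carbon is untouched and now carries the only stereochemical information.

Step 5
Reactants: 11 (2R)-2-tert-butyl-5-methylidene-1,3-dioxolan-4-one; 12 buta-1,3-diene
Product: 13 (2R,5S)-2-tert-butyl-1,3-dioxaspiro[4.5]dec-7-en-4-one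
Conditions: toluene, BHT (cat.), sealed vessel, 110 °C
Reagents that add atoms: none
Why: Thermal Diels–Alder reaction of a captodative exocyclic alkene; the diene adds to the face opposite the tert-butyl group, which makes the spiro carbon (the later C1') S. With an unsubstituted diene no endo/exo or regiochemical question arises.

Step 6
Reactants: 13 (2R,5S)-2-tert-butyl-1,3-dioxaspiro[4.5]dec-7-en-4-one; 2 methanol
Product: 14 methyl (1S)-1-hydroxycyclohex-3-ene-1-carboxylate
Conditions: NaOMe (cat.), MeOH, 0 °C to rt
Reagents that add atoms: methanol CO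
Why: Methoxide opens the lactone-acetal by transesterification and the hemiacetal alkoxide expels pivalaldehyde; C1' is not involved.

Step 7
Reactants: 14 methyl (1S)-1-hydroxycyclohex-3-ene-1-carboxylate
Product: 15 methyl (1S)-1-(methoxymethoxy)cyclohex-3-ene-1-carboxylate
Conditions: MOMCl, i-Pr2NEt, Bu4NI (cat.), CH2Cl2, 40 °C
Reagents that add atoms: chloromethyl methyl ether COCCl
Why: Williamson-type O-alkylation of the tertiary alcohol with an oxocarbenium-like electrophile under iodide catalysis; an acetal cap cannot migrate to a neighbouring alkoxide in step 9, as a silyl or acyl group would.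

Step 8
Reactants: 15 methyl (1S)-1-(methoxymethoxy)cyclohex-3-ene-1-carboxylate
Product: 16 (1S)-1-(methoxymethoxy)cyclohex-3-ene-1-carbaldehyde
Conditions: i-Bu2AlH, CH2Cl2, −78 °C; aq. KNa tartrate
Reagents that add atoms: none
Why: Partial reduction of an ester; the α-alkoxy group chelates aluminium in the tetrahedral intermediate, which therefore survives at −78 °C and releases the aldehyde only on work-up.

Step 9
Reactants: 6 1-[5-(3-{[tert-butyl(dimethyl)silyl]oxy}propyl)-2-hydroxy-3-methoxyphenyl]ethan-1-one; 16 (1S)-1-(methoxymethoxy)cyclohex-3-ene-1-carbaldehyde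
Product: 17 (2E)-1-[5-(3-{[tert-butyl(dimethyl)silyl]oxy}propyl)-2-hydroxy-3-methoxyphenyl]-3-[(1S)-1-(methoxymethoxy)cyclohex-3-en-1-yl]prop-2-en-1-one
Conditions: KOH, EtOH–THF, 0 °C to rt; cold aq. citric acid
Reagents that add atoms: none
Why: Claisen–Schmidt condensation with a non-enolisable aldehyde; E1cB dehydration gives the E enone. In strong base the product rests as the ring-open phenoxide, so a cold acidic quench should return the hydrogen-bonded 2'-hydroxy enone before it can close.

Step 10
Reactants: 17 (2E)-1-[5-(3-{[tert-butyl(dimethyl)silyl]oxy}propyl)-2-hydroxy-3-methoxyphenyl]-3-[(1S)-1-(methoxymethoxy)cyclohex-3-en-1-yl]prop-2-en-1-one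
Product: 18 (2S)-6-(3-{[tert-butyl(dimethyl)silyl]oxy}propyl)-8-methoxy-2-[(1S)-1-(methoxymethoxy)cyclohex-3-en-1-yl]-2,3-dihydro-4H-chromen-4-one
Conditions: quinidine-derived thiourea [1-(3,5-bis(trifluoromethyl)phenyl)-3-((9R)-6'-methoxycinchonan-9-yl)thiourea] (10 mol%), toluene, −20 °C
Reagents that add atoms: none
Why: Bifunctional cinchona amine–thiourea catalysis of an intramolecular oxa-Michael addition (6-endo-trig): the thiourea binds the enone carbonyl and the quinuclidine delivers the phenol as a general base. C2 is set by the catalyst, because the two arms of C1' are too alike for the substrate to exert a bias.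

Step 11
Reactants: 18 (2S)-6-(3-{[tert-butyl(dimethyl)silyl]oxy}propyl)-8-methoxy-2-[(1S)-1-(methoxymethoxy)cyclohex-3-en-1-yl]-2,3-dihydro-4H-chromen-4-one
Product: 20 (2S)-6-(3-{[tert-butyl(dimethyl)silyl]oxy}propyl)-3-diazo-8-methoxy-2-[(1S)-1-(methoxymethoxy)cyclohex-3-en-1-yl]-2,3-dihydro-4H-chromen-4-one, via trifluoroacetyl ketone 19 (not isolated)
Conditions: LiN(SiMe3)2, THF, −78 °C; CF3CO2CH2CF3, −78 °C; then MsN3, Et3N, H2O, MeCN, rt
Reagents that add atoms: methanesulfonyl azide CS(=O)(=O)N=[N+]=[N-]
Why: Detrifluoroacetylative diazo transfer: the kinetic lithium enolate is C-acylated at −78 °C before it can expel the phenoxide, and the 1,3-diketone then takes up two nitrogens from the azide with loss of the trifluoroacetyl group as the sulfonamide. Once C3 is diazo-substituted, C2 can no longer epimerise through an enolate.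

Step 12
Reactants: 20 (2S)-6-(3-{[tert-butyl(dimethyl)silyl]oxy}propyl)-3-diazo-8-methoxy-2-[(1S)-1-(methoxymethoxy)cyclohex-3-en-1-yl]-2,3-dihydro-4H-chromen-4-one; 2 methanol
Product: 23 methyl (2S,3S)-5-(3-{[tert-butyl(dimethyl)silyl]oxy}propyl)-7-methoxy-2-[(1S)-1-(methoxymethoxy)cyclohex-3-en-1-yl]-2,3-dihydro-1-benzofuran-3-carboxylate, via ketene 21 (not isolated), via cis ester 22 (not isolated)
Conditions: hν (λ > 300 nm, Pyrex), degassed MeOH, 0 °C; then NaOMe (cat.), 0 °C to rt; AcOH quench
Reagents that add atoms: methanol CO
Why: Excitation of the diazo ketone, which the ring holds s-cis, causes loss of N2 concerted with a 1,2-shift of the aryl carbon C4a from the carbonyl carbon to the diazo carbon; this is a photochemical Wolff rearrangement with ring contraction, the closest models being 2-diazo-1-tetralone to an indane-1-carboxylate and 3-diazochroman-4-one to a 2,3-dihydrobenzofuran-3-carboxylate. The new C3–C3a bond turns the pyranone into the dihydrofuran ring; the ring is closed by migration, not by an exo or endo cyclisation, and the former carbonyl carbon leaves the ring as the ketene carbon of 21. Methanol adds to the ketene and the ester enol is protonated mainly on the face away from the C2 substituent, which gives chiefly the cis ester 22. Catalytic NaOMe then equilibrates C3 through the ester enolate, and the tertiary C1' group on the fixed C2 centre drives the mixture to the trans ester 23, so C3 is under thermodynamic control by C2. The step needs migration to outrun carbene chemistry (hydride shift from C2, insertion into O–H or into the OCH2O group); the s-cis lock and direct, unsensitised irradiation at low temperature secure this, and the aryl carbon is the only group on the carbonyl that can migrate. C2 and C1' take no part, and the equilibration is kept cold and short so that the ester enolate does not eliminate the C2–O1 bond.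

Step 13
Reactants: 23 methyl (2S,3S)-5-(3-{[tert-butyl(dimethyl)silyl]oxy}propyl)-7-methoxy-2-[(1S)-1-(methoxymethoxy)cyclohex-3-en-1-yl]-2,3-dihydro-1-benzofuran-3-carboxylate
Product: 24 [(2S,3R)-5-(3-{[tert-butyl(dimethyl)silyl]oxy}propyl)-7-methoxy-2-[(1S)-1-(methoxymethoxy)cyclohex-3-en-1-yl]-2,3-dihydro-1-benzofuran-3-yl]methanol
Conditions: LiAlH4, THF, 0 °C
Reagents that add atoms: none
Why: Hydride reduction of the ester to the primary alcohol; addition to the carbonyl is faster than enolisation, so C3 keeps its configuration (the descriptor changes only by priority), and the acetal and silyl ether are inert.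

Step 14
Reactants: 24 [(2S,3R)-5-(3-{[tert-butyl(dimethyl)silyl]oxy}propyl)-7-methoxy-2-[(1S)-1-(methoxymethoxy)cyclohex-3-en-1-yl]-2,3-dihydro-1-benzofuran-3-yl]methanol; 2 methanol
Product: 25 (1S)-1-[(2S,3R)-3-(hydroxymethyl)-5-(3-hydroxypropyl)-7-methoxy-2,3-dihydro-1-benzofuran-2-yl]cyclohex-3-en-1-ol
Conditions: HCl (aq., 0.5 equiv), MeOH, 45 °C
Reagents that add atoms: none
Why: Acid-catalysed transacetalisation to methanol removes the methoxymethyl group and the same conditions solvolyse the primary silyl ether; no carbon stereocentre is involved.

Step 15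
Reactants: 25 (1S)-1-[(2S,3R)-3-(hydroxymethyl)-5-(3-hydroxypropyl)-7-methoxy-2,3-dihydro-1-benzofuran-2-yl]cyclohex-3-en-1-ol
Product: 26 (1S,3S,6R)-3-[(2S,3R)-3-(hydroxymethyl)-5-(3-hydroxypropyl)-7-methoxy-2,3-dihydro-1-benzofuran-2-yl]-7-oxabicyclo[4.1.0]heptan-3-ol
Conditions: VO(acac)2 (cat.), t-BuOOH, CH2Cl2, 0 °C to rt
Reagents that add atoms: tert-butyl hydroperoxide CC(C)(C)OO
Why: Hydroxyl-directed epoxidation: the tertiary homoallylic hydroxyl binds pentavalent vanadium, which delivers the peroxide oxygen to the alkene face cis to the C1' hydroxyl. The dihydrobenzofuranyl group sits equatorial, so the hydroxyl is axial as delivery requires, and the two primary hydroxyls are too far from the alkene to compete.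

Step 16
Reactants: 26 (1S,3S,6R)-3-[(2S,3R)-3-(hydroxymethyl)-5-(3-hydroxypropyl)-7-methoxy-2,3-dihydro-1-benzofuran-2-yl]-7-oxabicyclo[4.1.0]heptan-3-ol; 2 methanol
Product: 27 target
Conditions: CSA (cat.), MeOH, 0 °C to rt
Reagents that add atoms: methanol CO
Why: Acid-catalysed anti opening of the epoxide under Fürst–Plattner control: in the half-chair with the large C1' substituent equatorial, diaxial opening is possible only by attack at C4'. This puts the methoxy group trans to the C3' hydroxyl and leaves that hydroxyl cis to the C1' hydroxyl.

## Compound list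

1 | dihydroconiferyl alcohol, 4-(3-hydroxypropyl)-2-methoxyphenol | COc1cc(CCCO)ccc1O | starting material
2 | methanol | CO | starting material
3 | 4-(3-acetoxypropyl)-2-methoxyphenyl acetate | COc1cc(CCCOC(C)=O)ccc1OC(C)=O | intermediate (not isolated)
4 | 3-(3-acetyl-4-hydroxy-5-methoxyphenyl)propyl acetate | COc1cc(CCCOC(C)=O)cc(C(C)=O)c1O | intermediate (not isolated)
5 | 1-[2-hydroxy-5-(3-hydroxypropyl)-3-methoxyphenyl]ethan-1-one | COc1cc(CCCO)cc(C(C)=O)c1O | intermediate
6 | 1-[5-(3-{[tert-butyl(dimethyl)silyl]oxy}propyl)-2-hydroxy-3-methoxyphenyl]ethan-1-one | COc1cc(CCCO[Si](C)(C)C(C)(C)C)cc(C(C)=O)c1O | intermediate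
7 | (R)-lactic acid | C[C@@H](O)C(=O)O | starting material
8 | pivalaldehyde | CC(C)(C)C=O | starting material
9 | (2R,5R)-2-tert-butyl-5-methyl-1,3-dioxolan-4-one (cis) | C[C@H]1O[C@@H](C(C)(C)C)OC1=O | intermediate
10 | 5-bromo-2-tert-butyl-5-methyl-1,3-dioxolan-4-one (acetal carbon as in 9, both C5 epimers) | CC1(Br)O[C@@H](C(C)(C)C)OC1=O | intermediate (not isolated)
11 | (2R)-2-tert-butyl-5-methylidene-1,3-dioxolan-4-one | C=C1O[C@@H](C(C)(C)C)OC1=O | intermediate
12 | buta-1,3-diene | C=CC=C | starting material
13 | (2R,5S)-2-tert-butyl-1,3-dioxaspiro[4.5]dec-7-en-4-one | CC(C)(C)[C@H]1OC(=O)[C@]2(CC=CCC2)O1 | intermediate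
14 | methyl (1S)-1-hydroxycyclohex-3-ene-1-carboxylate | COC(=O)[C@]1(O)CCC=CC1 | intermediate
15 | methyl (1S)-1-(methoxymethoxy)cyclohex-3-ene-1-carboxylate | COC(=O)[C@]1(OCOC)CCC=CC1 | intermediate
16 | (1S)-1-(methoxymethoxy)cyclohex-3-ene-1-carbaldehyde | O=C[C@]1(OCOC)CCC=CC1 | intermediate
17 | (2E)-1-[5-(3-{[tert-butyl(dimethyl)silyl]oxy}propyl)-2-hydroxy-3-methoxyphenyl]-3-[(1S)-1-(methoxymethoxy)cyclohex-3-en-1-yl]prop-2-en-1-one | COc1cc(CCCO[Si](C)(C)C(C)(C)C)cc(C(=O)/C=C/[C@]2(OCOC)CCC=CC2)c1O | intermediate
18 | (2S)-6-(3-{[tert-butyl(dimethyl)silyl]oxy}propyl)-8-methoxy-2-[(1S)-1-(methoxymethoxy)cyclohex-3-en-1-yl]-2,3-dihydro-4H-chromen-4-one | COc1cc(CCCO[Si](C)(C)C(C)(C)C)cc2c1O[C@H]([C@]1(OCOC)CCC=CC1)CC2=O | intermediate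
19 | 3-(trifluoroacetyl) derivative of 18 (enolised 1,3-diketone, C2 as in 18) | COc1cc(CCCO[Si](C)(C)C(C)(C)C)cc2c1O[C@H]([C@]1(OCOC)CCC=CC1)C(C(=O)C(F)(F)F)C2=O | intermediate (not isolated)
20 | (2S)-6-(3-{[tert-butyl(dimethyl)silyl]oxy}propyl)-3-diazo-8-methoxy-2-[(1S)-1-(methoxymethoxy)cyclohex-3-en-1-yl]-2,3-dihydro-4H-chromen-4-one | COc1cc(CCCO[Si](C)(C)C(C)(C)C)cc2c1O[C@H]([C@]1(OCOC)CCC=CC1)C(=[N+]=[N-])C2=O | intermediate
21 | (2S)-5-(3-{[tert-butyl(dimethyl)silyl]oxy}propyl)-7-methoxy-2-[(1S)-1-(methoxymethoxy)cyclohex-3-en-1-yl]-3-(oxomethylidene)-2,3-dihydro-1-benzofuran (ketene) | COc1cc(CCCO[Si](C)(C)C(C)(C)C)cc2c1O[C@H]([C@]1(OCOC)CCC=CC1)C2=C=O | intermediate (not isolated)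
22 | methyl (2S,3R)-5-(3-{[tert-butyl(dimethyl)silyl]oxy}propyl)-7-methoxy-2-[(1S)-1-(methoxymethoxy)cyclohex-3-en-1-yl]-2,3-dihydro-1-benzofuran-3-carboxylate (cis) | COc1cc(CCCO[Si](C)(C)C(C)(C)C)cc2c1O[C@H]([C@]1(OCOC)CCC=CC1)[C@@H]2C(=O)OC | intermediate (not isolated)
23 | methyl (2S,3S)-5-(3-{[tert-butyl(dimethyl)silyl]oxy}propyl)-7-methoxy-2-[(1S)-1-(methoxymethoxy)cyclohex-3-en-1-yl]-2,3-dihydro-1-benzofuran-3-carboxylate (trans) | COc1cc(CCCO[Si](C)(C)C(C)(C)C)cc2c1O[C@H]([C@]1(OCOC)CCC=CC1)[C@H]2C(=O)OC | intermediate
24 | [(2S,3R)-5-(3-{[tert-butyl(dimethyl)silyl]oxy}propyl)-7-methoxy-2-[(1S)-1-(methoxymethoxy)cyclohex-3-en-1-yl]-2,3-dihydro-1-benzofuran-3-yl]methanol | COc1cc(CCCO[Si](C)(C)C(C)(C)C)cc2c1O[C@H]([C@]1(OCOC)CCC=CC1)[C@H]2CO | intermediate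
25 | (1S)-1-[(2S,3R)-3-(hydroxymethyl)-5-(3-hydroxypropyl)-7-methoxy-2,3-dihydro-1-benzofuran-2-yl]cyclohex-3-en-1-ol | COc1cc(CCCO)cc2c1O[C@H]([C@]1(O)CCC=CC1)[C@H]2CO | intermediate
26 | (1S,3S,6R)-3-[(2S,3R)-3-(hydroxymethyl)-5-(3-hydroxypropyl)-7-methoxy-2,3-dihydro-1-benzofuran-2-yl]-7-oxabicyclo[4.1.0]heptan-3-ol (oxirane oxygen cis to the hydroxyl) | COc1cc(CCCO)cc2c1O[C@H]([C@]1(O)CC[C@H]3O[C@H]3C1)[C@H]2CO | intermediate
27 | (1S,3S,4S)-1-[(2S,3R)-3-(hydroxymethyl)-5-(3-hydroxypropyl)-7-methoxy-2,3-dihydro-1-benzofuran-2-yl]-4-methoxycyclohexane-1,3-diol | COc1cc(CCCO)cc2c1O[C@H]([C@]1(O)CC[C@H](OC)[C@@H](O)C1)[C@H]2CO | target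

## Step count and least certain steps

Total: 16 steps. Longest linear sequence: 14 steps (steps 3 to 16, from 7); the arene branch is steps 1, 2 and 9 to 16.

**Step 12 (key step).**
- Risk: nitrogen may leave along a stepwise path, so that a carbene lives long enough for hydride shift from C2 (aromatising the pyranone) or for insertion into the methanol O–H or the OCH2O group. Equilibration at C3 may be incomplete, or the ester enolate may eliminate the C2–O1 bond.
- Fallback: this sets out from 18 and returns at 23. Oxidative ring contraction of 18 with the trivalent iodine reagent PhI(OAc)2 in HC(OMe)3–MeOH with catalytic H2SO4 at 0 °C would make the same C3–C3a bond without a diazo compound or carbene: iodination of the enol ether at C3, 1,2-shift of the aryl carbon from the ketal carbon, orthoester to ester. The same NaOMe equilibration then gives 23. The acetal and silyl ether are the groups to watch under the acid. The detour isolates no new compound, F0.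

**Step 10.**
- Risk: poor facial discrimination by the catalyst on an unactivated enone with a tertiary β-substituent, or reversible closure eroding the kinetic preference. The C2 epimer would differ from 18 only remotely and would be hard to remove.
- Fallback: this sets out from 6 and 16 and returns at 18. C-acylation of the dianion of 6 with Boc2O (LiN(SiMe3)2, THF, −78 °C) would give the tert-butyl β-keto ester F1. Knoevenagel condensation with 16 (piperidine, AcOH, toluene, molecular sieves) would give the alkylidene β-keto ester F2. The same thiourea, now binding the 1,3-dicarbonyl at two points, would close it to the tert-butyl chromanone-3-carboxylate F3. TsOH in toluene at 80 °C would remove the tert-butyl group and CO2 to give 18; the acetal and silyl ether must be monitored there.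

**Step 11.**
- Risk: β-elimination of the phenoxide from the C3 enolate, with unselective re-closure and loss of configuration at C2, or incomplete acylation of a hindered enolate.
- Fallback: this sets out from 18 and returns at 20. α-Oximation without an enolate (isoamyl nitrite, Me3SiCl, CH2Cl2, −20 °C) would give the 3-hydroxyimino ketone F4. A Forster reaction with chloramine (from aqueous NH3 and NaOCl; NaOH, THF–H2O, 0 °C) would then convert the oxime into the diazo ketone 20.

**Step 9.**
- Risk: slow condensation of a neopentyl-type aldehyde, and premature base-mediated closure of the phenoxide onto the enone, which would set C2 without control.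
- Fallback: this sets out from 6 and 16 and returns at 17. Allylation of the phenol (allyl bromide, K2CO3, acetone) would give the allyl ether F5. A kinetic aldol addition (LiN(SiMe3)2, THF, −78 °C, then 16) would give the β-hydroxy ketone F6. Dehydration with the Burgess reagent (toluene, 50 °C) would give the O-allyl enone F7. Deallylation with zerovalent palladium (Pd(PPh3)4, morpholine, THF, rt) would release 17 under conditions that do not close the ring.

## Further compounds

F0 | step 12 | none | none
F1 | step 10 | tert-butyl 3-[5-(3-{[tert-butyl(dimethyl)silyl]oxy}propyl)-2-hydroxy-3-methoxyphenyl]-3-oxopropanoate | COc1cc(CCCO[Si](C)(C)C(C)(C)C)cc(C(=O)CC(=O)OC(C)(C)C)c1O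
F2 | step 10 | tert-butyl 2-[5-(3-{[tert-butyl(dimethyl)silyl]oxy}propyl)-2-hydroxy-3-methoxybenzoyl]-3-[(1S)-1-(methoxymethoxy)cyclohex-3-en-1-yl]prop-2-enoate (alkene geometry not defined) | COc1cc(CCCO[Si](C)(C)C(C)(C)C)cc(C(=O)C(=C[C@]2(OCOC)CCC=CC2)C(=O)OC(C)(C)C)c1O
F3 | step 10 | tert-butyl (2S)-6-(3-{[tert-butyl(dimethyl)silyl]oxy}propyl)-8-methoxy-2-[(1S)-1-(methoxymethoxy)cyclohex-3-en-1-yl]-4-oxo-3,4-dihydro-2H-chromene-3-carboxylate (C3 enolisable, not defined) | COc1cc(CCCO[Si](C)(C)C(C)(C)C)cc2c1O[C@H]([C@]1(OCOC)CCC=CC1)C(C(=O)OC(C)(C)C)C2=O
F4 | step 11 | (2S)-6-(3-{[tert-butyl(dimethyl)silyl]oxy}propyl)-3-(hydroxyimino)-8-methoxy-2-[(1S)-1-(methoxymethoxy)cyclohex-3-en-1-yl]-2,3-dihydro-4H-chromen-4-one | COc1cc(CCCO[Si](C)(C)C(C)(C)C)cc2c1O[C@H]([C@]1(OCOC)CCC=CC1)C(=NO)C2=O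
F5 | step 9 | 1-[2-(allyloxy)-5-(3-{[tert-butyl(dimethyl)silyl]oxy}propyl)-3-methoxyphenyl]ethan-1-one | C=CCOc1c(OC)cc(CCCO[Si](C)(C)C(C)(C)C)cc1C(C)=O
F6 | step 9 | 1-[2-(allyloxy)-5-(3-{[tert-butyl(dimethyl)silyl]oxy}propyl)-3-methoxyphenyl]-3-hydroxy-3-[(1S)-1-(methoxymethoxy)cyclohex-3-en-1-yl]propan-1-one (both carbinol epimers) | C=CCOc1c(OC)cc(CCCO[Si](C)(C)C(C)(C)C)cc1C(=O)CC(O)[C@]1(OCOC)CCC=CC1
F7 | step 9 | (2E)-1-[2-(allyloxy)-5-(3-{[tert-butyl(dimethyl)silyl]oxy}propyl)-3-methoxyphenyl]-3-[(1S)-1-(methoxymethoxy)cyclohex-3-en-1-yl]prop-2-en-1-one | C=CCOc1c(OC)cc(CCCO[Si](C)(C)C(C)(C)C)cc1C(=O)/C=C/[C@]1(OCOC)CCC=CC1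
A1 | alternative 1 | methyl (1S)-1-[(dimethylsilyl)oxy]-4-methoxycyclohex-3-ene-1-carboxylate | COC(=O)[C@]1(O[SiH](C)C)CCC(OC)=CC1
A2 | alternative 1 | methyl 2-methoxy-7,7-dimethyl-6-oxa-7-silabicyclo[3.2.1]octane-5-carboxylate (bridged oxasilolane, configuration as in the SMILES) | COC(=O)[C@]1(O[Si]2(C)C)CC[C@H](OC)[C@@H]2C1
A3 | alternative 1 | methyl (1S,3S,4S)-1,3-dihydroxy-4-methoxycyclohexane-1-carboxylate | COC(=O)[C@]1(O)CC[C@H](OC)[C@@H](O)C1
A4 | alternative 2 | (5S)-1-[(2S,3R)-3-({[tert-butyl(dimethyl)silyl]oxy}methyl)-5-(3-{[tert-butyl(dimethyl)silyl]oxy}propyl)-7-methoxy-2,3-dihydro-1-benzofuran-2-yl]-5-methoxyheptane-1,6-dione (configuration as in the SMILES) | COc1cc(CCCO[Si](C)(C)C(C)(C)C)cc2c1O[C@H](C(=O)CC[C@H](OC)C(C)=O)[C@H]2CO[Si](C)(C)C(C)(C)C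
A5 | alternative 2 | 3-hydroxy-3-(dihydrobenzofuran-2-yl)-6-methoxycyclohexanone (bis-silyl ether, configuration as in the SMILES) | COc1cc(CCCO[Si](C)(C)C(C)(C)C)cc2c1O[C@H]([C@]1(O)CC[C@H](OC)C(=O)C1)[C@H]2CO[Si](C)(C)C(C)(C)C
A6 | alternative 3 | 2-[2-(benzyloxy)-1-(4-methylbenzenesulfonyl)ethyl]-4-(3-{[tert-butyl(dimethyl)silyl]oxy}propyl)-6-methoxyphenol (racemic) | COc1cc(CCCO[Si](C)(C)C(C)(C)C)cc(C(COCc2ccccc2)S(=O)(=O)c2ccc(C)cc2)c1O
A7 | alternative 3 | dimethylsulfonium 2-oxohex-5-en-1-ylide | C=CCCC(=O)[CH-][S+](C)C
A8 | alternative 3 | trans-2-(pent-4-enoyl)-3-(benzyloxymethyl)dihydrobenzofuran (configuration as in the SMILES) | COc1cc(CCCO[Si](C)(C)C(C)(C)C)cc2c1O[C@H](C(=O)CCC=C)[C@H]2COCc3ccccc3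
A9 | alternative 3 | (1S)-1-[(2S,3R)-3-[(benzyloxy)methyl]-5-(3-{[tert-butyl(dimethyl)silyl]oxy}propyl)-7-methoxy-2,3-dihydro-1-benzofuran-2-yl]cyclohex-3-en-1-ol | COc1cc(CCCO[Si](C)(C)C(C)(C)C)cc2c1O[C@H]([C@]1(O)CCC=CC1)[C@H]2COCc1ccccc1
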